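The numbers in the tables come from a simulation for substances that don't exist; the scatter is artificial.

Count the doublings of the odds of D before drawing any straight line through this flask.

| flask | Z | L | remark | time |
|---|---|---|---|---|
| north | 0.14 M | 0.42 M | run made earlier |  |
| south-west | 0.32 M | 0.42 M | run made earlier |  |
| west | 0.21 M | 0.84 M | run made earlier |  |
| flask | 0.21 M | 0.420 M |  | 3.0 min |

| run | time / min | D / % | Z / % | X / % |
|---|---|---|---|---|
| north | 0.417 | 1.8 | 53.3 | 45.5 |
| north | 1.33 | 8.9 | 48.0 | 43.6 |
| north | 2.50 | 28.3 | 36.8 | 34.4 |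
| north | 4.00 | 61.1 | 19.6 | 19.7 |
| south-west | 0.417 | 2.8 | 51.9 | 45.5 |
| south-west | 1.33 | 23.5 | 39.1 | 38.4 |
| south-west | 2.50 | 65.9 | 16.4 | 18.7 |
| south-west | 4.00 | 88.9 | 6.0 | 6.5 |
| west | 0.417 | 7.0 | 49.1 | 44.1 |
| west | 1.33 | 55.2 | 19.2 | 24.8 |
| west | 2.50 | 93.9 | 1.7 | 3.0 |
| west | 4.00 | 99.9 | 0 | 0.1 |

(standard deviation of a reading: 0.5 percentage points)

1. concentration of D at 3.0 min, in M
2. concentration of Z at 3.0 min, in M
3. concentration of X at 3.0 min, in M

- what was read earlier has a scatter of 0.5 percentage points, one standard deviation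

Two chemists dispute the flask. Amounts of D, Z and X below are fractions of the Z charged. L stands at 0.420 M in the flask, as in the north and south-west runs, so both chemists interpolate on the Z charge.

The first holds that D comes at a steady pace. At 0.417 min the north run read 1.8% and the south-west run 2.8%. That puts the flask at 2.19%. His line then reaches 15.7% at 3.0 min.

The second holds that D breeds D, which is autocatalysis. Between 1.33 min and 2.50 min, the odds of D against the rest of the Z charged grow at 1.19 min⁻¹ in the north run and 1.57 min⁻¹ in the south-west run. For the flask she interpolates 1.34 min⁻¹. So her doubling time of the odds is 0.517 min.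

Her flask starts from interpolated odds of 0.179 at 1.33 min. Up to 3.0 min she counts 3.23 doublings, which gives D 62.7%. I commit to her count, far above his line.

The forecast takes her side; its words are “so it is autocatalytic”. It gives D 54.8%, Z 22.9% and X 22.4%, so its D lies below my count.

The flask at 3.0 min holds D 59.7%, Z 19.6% and X 20.6%, which is 0.125 M, 0.0412 M and 0.0434 M. The forecast's D and X stand within tolerance, and its Z is high by a factor of 1.16. My count overshoots D by 3 percentage points. The steady line holds early in the flask: at 0.300 min it gives 1.58%, and D stands at 1.61%.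

    Z ⇌ X (K = 0.900, k = 0.0650 s⁻¹)
    Z + L → D + E (k = 0.00220 L mol⁻¹ s⁻¹)
    Z + L + E → D + 2 E (k = 0.580 L² mol⁻² s⁻¹)

Now read the same flask at 8.0 min. From 1.33 min the count is 12.9 doublings, which leaves 0.0730% outside D. That flask holds D 99.0%, with Z 0.490% and X 0.534%, more outside D than the count gives. Its L stands at 50.5% of its own charge.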